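In the oak run at 41 °C, isomer of the product climbs from 18.1% to 34.4% of the substrate charged while mono adduct goes from 19.0% to 21.4%, and two chemists read that differently.

| flask | substrate | reagent | temperature | remark | time |
|---|---|---|---|---|---|
| alder | 0.25 M | 0.90 M | 16 °C | run made earlier |  |
| oak | 0.38 M | 0.90 M | 41 °C | run made earlier |  |
| eta | 0.50 M | 0.900 M | 20 °C |  | 20 min |
| gamma | 0.50 M | 0.900 M | 50 °C |  | 20 min |
| alpha | 0.50 M | 0.900 M | 35 °C |  | 20 min |
| zeta | 0.50 M | 0.900 M | 5 °C |  | 20 min |

- alder (time / min: mono adduct / %, bis adduct / %, isomer of the product / %): 1.00: 2.6, 0, 0; 1.50: 3.6, 0.4, 0; 2.50: 3.9, 0, 0; 4.00: 7.6, 0, 2.4; 8.00: 11.6, 0.2, 0.7; 12.0: 16.0, 1.8, 4.1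
- oak (time / min: mono adduct / %, bis adduct / %, isomer of the product / %): 0.333: 8.6, 0, 0.9; 0.833: 14.2, 0.2, 4.4; 1.33: 16.7, 0.9, 11.2; 2.00: 19.0, 1.5, 18.1; 4.00: 21.4, 5.5, 34.4

(standard deviation of a reading: 1 percentage point)

- what was read earlier has a scatter of 1 percentage point, one standard deviation

* the flask that comes out highest in share of mono adduct in all that became mono adduct or bis adduct or isomer of the product, or "all alike" when all lie within 1.5 percentage points (eta / gamma / alpha / zeta / all alike)
* share of mono adduct in all that became mono adduct or bis adduct or isomer of the product, eta
* share of mono adduct in all that became mono adduct or bis adduct or isomer of the product, gamma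
* share of mono adduct in all that became mono adduct or bis adduct or isomer of the product, alpha
* share of mono adduct in all that became mono adduct or bis adduct or isomer of the product, zeta

The first chemist sees a chain from substrate through mono adduct to isomer, with a smaller leak to bis adduct, so the share of mono adduct falls steeply as conversion rises, and possible isomer reversibility could raise the hot values slightly. This view is the forecast: “Mono is therefore consumed faster than it forms”. It names zeta as highest and gives 89% for zeta, 54% for eta, 5% for alpha and 0.7% for gamma.

The second chemist, who speaks here, holds that mono adduct and isomer form an equilibrium. Divide the isomer gained per minute by the mean mono adduct over the same interval, which gives an apparent constant. In oak it is 0.577 /min at an isomer-to-mono ratio of 0.821, but 0.403 /min at 1.30. For a reversible step this constant falls on a straight line against the ratio, and the line reaches zero at the stop ratio, the equilibrium constant: 2.41. This is a rough reading, given the scatter of 1 percentage point.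

One over one plus the stop ratio is 29.3%, the balance share: mono adduct over mono adduct plus isomer at equilibrium. The slope of the same line gives a relaxation time of 0.809 min at oak's temperature. That is far shorter than 20 min, so hot gamma should stand at balance, assuming the ratio carries over from oak. Taking the part of bis adduct among the products as it stands in oak's last reading, I commit gamma to 26.7%, against the forecast's 0.7%.

The flasks give 84.6% in zeta, 45.0% in eta, 23.3% in alpha and 20.6% in gamma.

    substrate + reagent → mono adduct (k = 0.00290 /M/s, Ea = 79.0 kJ/mol)
    substrate + reagent → other mono adduct (k = 9.40 × 10⁻⁵ /M/s, Ea = 62.0 kJ/mol)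
    reagent + mono adduct → bis adduct (k = 0.00100 /M/s, Ea = 60.0 kJ/mol)
    reagent + other mono adduct → bis adduct (k = 5.00 × 10⁻⁴ /M/s, Ea = 76.0 kJ/mol)
    mono adduct ⇌ isomer of the product (K = 2.80, k = 0.00730 /s, Ea = 84.0 kJ/mol, ΔH = −9.00 kJ/mol)
    (constants at 35 °C)

In gamma, mono adduct stands at 20.2% and isomer at 48.9%, so the pair is 29.2% mono adduct, beside the balance share of 29.3% read in oak; in alpha it is 27.4%. The chain keeps its region in zeta, where the isomer-to-mono ratio is 0.136, less than the stop ratio read in oak, and mono adduct at the asked time is made 3.29 times faster than used up, each step taken net.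

The runs stem from a simulated flask from invented constants; the scatter is artificial.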